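The route rests on the C7–C8 bond, which lies in the acyclic, unfunctionalised C7–C9 methylene tether between the methyl-bearing stereocentres C6 and C10 (C1 is the chlorohydrin methyl, C4 the ketone, C17 the CH2 on furan C3). Since no functional group polarises either carbon, the bond is made by anodic co-decarboxylation of two acids: a C5–C7 acid with a silyl ether at C5 and a C8–C11 acid with a benzyl ether at C11, both from one chiral bromohydrin. One operation joins two primary radicals, closes no ring (the furan ring arrives later) and creates no stereocentre. The furan-bearing diene tail and the threonine-derived chlorohydrin head are then attached at C11 and C5.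

Key step: step 6

Remark: (S)-3-bromo-2-methylpropan-1-ol is taken as a catalogue compound. All configurations were re-derived: both methyl centres end as (6R,10R), and each threonine carbon is inverted once overall to give (2S,3S).

Step 1
Reactants: 1 (S)-3-bromo-2-methylpropan-1-ol
Product: 2 (S)-(3-bromo-2-methylpropoxy)(tert-butyl)diphenylsilane
Conditions: TBDPSCl, imidazole, CH2Cl2, 0 °C → rt
Reagents that add atoms: tert-butyl(chloro)diphenylsilane, CC(C)(C)[Si](Cl)(c1ccccc1)c1ccccc1
Why: Silyl ether formation at the primary hydroxyl gives an ether that withstands the Grignard reagent and the electrolysis and leaves the stereocentre untouched.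

Step 2
Reactants: 2 (S)-(3-bromo-2-methylpropoxy)(tert-butyl)diphenylsilane
Product: 4 (R)-4-[(tert-butyldiphenylsilyl)oxy]-3-methylbutanoic acid, via alkylmagnesium bromide 3 (not isolated)
Conditions: Mg, BrCH2CH2Br (cat.), THF, 45 °C; CO2 (g), −20 °C → rt; 1 M HCl
Reagents that add atoms: carbon dioxide, O=C=O
Why: Grignard formation from the primary bromide and carboxylation with CO2 add the carboxyl carbon that is given up again at the anode, and the centre that becomes C6 is a spectator whose descriptor changes from S to R by priority alone.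

Step 3
Reactants: 1 (S)-3-bromo-2-methylpropan-1-ol
Product: 5 (S)-[(3-bromo-2-methylpropoxy)methyl]benzene
Conditions: BnOC(=NH)CCl3, TfOH (cat.), cyclohexane/CH2Cl2, 0 °C → rt
Reagents that add atoms: benzyl 2,2,2-trichloroacetimidate, N=C(OCc1ccccc1)C(Cl)(Cl)Cl
Why: Acid-catalysed O-benzylation with the trichloroacetimidate avoids alkoxide formation, which would close the bromohydrin to an oxetane.

Step 4
Reactants: 5 (S)-[(3-bromo-2-methylpropoxy)methyl]benzene; 6 diethyl malonate
Product: 7 diethyl (R)-2-[3-(benzyloxy)-2-methylpropyl]malonate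
Conditions: NaH, NaI (cat.), THF/DMF, 0 → 70 °C
Reagents that add atoms: none
Why: Malonic ester alkylation, in which the sodium enolate of excess diethyl malonate displaces the primary bromide (activated in situ as the iodide) by SN2 at the carbon that becomes C9, remote from the stereocentre.

Step 5
Reactants: 7 diethyl (R)-2-[3-(benzyloxy)-2-methylpropyl]malonate
Product: 9 (R)-5-(benzyloxy)-4-methylpentanoic acid, via substituted malonic acid 8 (not isolated)
Conditions: KOH, EtOH/H2O, reflux; H2SO4 (aq.) to pH 1, reflux
Reagents that add atoms: potassium hydroxide, [K+].[OH-]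
Why: Saponification and acid-promoted decarboxylation of the malonic acid (second half of the malonic ester synthesis) leave the γ-branched acid, the benzyl ether being stable to aqueous base and to hot dilute acid.

Step 6
Reactants: 4 (R)-4-[(tert-butyldiphenylsilyl)oxy]-3-methylbutanoic acid; 9 (R)-5-(benzyloxy)-4-methylpentanoic acid
Product: 10 {[(2R,6R)-7-(benzyloxy)-2,6-dimethylheptyl]oxy}(tert-butyl)diphenylsilane
Conditions: 4 (3 equiv), 9 (1 equiv), KOH (5 mol% of total acid), MeOH, Pt anode, Pt cathode, undivided cell, ca. 0.3 A cm−2, 30 °C, until pH 8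
Reagents that add atoms: none
Why: Mixed Kolbe electrolysis: at the platinum anode at high current density both carboxylates are oxidised to acyloxy radicals, which lose CO2 to give the primary alkyl radicals centred on C7 (from 4) and C8 (from 9), and these recombine in the anode layer to form the C7–C8 bond. The closest known reaction type is the classical crossed Kolbe coupling of two alkanoic acids that carry remote ether or ester groups. No ring is closed and no stereocentre is created; C6 sits next to the C7 radical and C10 one methylene away from the C8 radical, but neither is itself a radical centre and alkyl radicals do not undergo 1,2-hydrogen shifts, so both configurations should be carried through unchanged. The only selectivity required is hetero- over homo-coupling, which is statistical and is secured with respect to 9 by the threefold excess of the two-step acid 4. Both radicals are primary and lack α-heteroatoms or α-branches, so they should dimerise instead of being oxidised on to cations, and the adsorbed carboxylate layer shields the aryl groups of the two ethers from the anode. The silyl and benzyl ethers give the two homodimers and 10 clearly different polarities, so 10 should be separable by chromatography.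

Step 7
Reactants: 10 {[(2R,6R)-7-(benzyloxy)-2,6-dimethylheptyl]oxy}(tert-butyl)diphenylsilane
Product: 11 (2R,6R)-7-[(tert-butyldiphenylsilyl)oxy]-2,6-dimethylheptan-1-ol
Conditions: H2 (1 atm), 10% Pd/C, EtOAc, rt
Reagents that add atoms: none
Why: Catalytic hydrogenolysis removes the benzyl ether selectively because the molecule still holds no alkene and the silyl ether is inert to H2/Pd.

Step 8
Reactants: 11 (2R,6R)-7-[(tert-butyldiphenylsilyl)oxy]-2,6-dimethylheptan-1-ol
Product: 12 (2R,6R)-7-[(tert-butyldiphenylsilyl)oxy]-2,6-dimethylheptanal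
Conditions: TEMPO (cat.), PhI(OAc)2, CH2Cl2, rt
Reagents that add atoms: none
Why: Oxoammonium-mediated (TEMPO) oxidation stops at the aldehyde under nearly neutral conditions, which limits enolisation at C10, and the aldehyde is carried on at once.

Step 9
Reactants: 12 (2R,6R)-7-[(tert-butyldiphenylsilyl)oxy]-2,6-dimethylheptanal
Product: 13 tert-butyl{[(2R,6R)-2,6-dimethyloct-7-yn-1-yl]oxy}diphenylsilane
Conditions: dimethyl (1-diazo-2-oxopropyl)phosphonate, K2CO3, MeOH, 0 °C → rt
Reagents that add atoms: dimethyl (1-diazo-2-oxopropyl)phosphonate, COP(=O)(OC)C(=[N+]=[N-])C(C)=O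
Why: Seyferth–Gilbert homologation in its Ohira–Bestmann form turns the aldehyde into the terminal alkyne C11≡C12 with mild carbonate base at low temperature, conditions under which α-methyl aldehydes are normally homologated faster than they epimerise.

Step 10
Reactants: 14 (5-chloropent-1-yn-1-yl)trimethylsilane
Product: 15 (5-iodopent-1-yn-1-yl)trimethylsilane
Conditions: NaI, acetone, reflux
Reagents that add atoms: sodium iodide, [Na+].[I-]
Why: Finkelstein halide exchange (SN2) driven by precipitation of NaCl gives the primary iodide needed for zinc insertion.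

Step 11
Reactants: 15 (5-iodopent-1-yn-1-yl)trimethylsilane; 16 3-bromofuran
Product: 18 [5-(furan-3-yl)pent-1-yn-1-yl]trimethylsilane, via alkylzinc iodide 17 (not isolated)
Conditions: Zn dust, LiCl, THF, 40 °C; then 16, Pd(OAc)2 (2 mol%), SPhos (4 mol%), THF, rt → 50 °C
Reagents that add atoms: none
Why: Zinc insertion into the primary iodide followed by Negishi sp3–sp2 cross-coupling with the heteroaryl bromide forms the C17–furan bond, the bulky electron-rich phosphine favouring reductive elimination over β-hydride elimination and the silyl cap keeping the alkyne out of the chemistry.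

Step 12
Reactants: 18 [5-(furan-3-yl)pent-1-yn-1-yl]trimethylsilane
Product: 19 3-(pent-4-yn-1-yl)furan
Conditions: K2CO3, MeOH, rt
Reagents that add atoms: none
Why: Base-mediated protodesilylation of the alkynylsilane in methanol frees the terminal alkyne without affecting the furan.

Step 13
Reactants: 19 3-(pent-4-yn-1-yl)furan
Product: 21 3-[(4E)-5-iodo-4-methylpent-4-en-1-yl]furan, via alkenyldimethylalane 20 (not isolated)
Conditions: Me3Al, Cp2ZrCl2 (0.25 equiv), CH2Cl2, 0 °C → rt; I2, THF, −30 → 0 °C
Reagents that add atoms: trimethylaluminium, C[Al](C)C; iodine, II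
Why: Zirconium-catalysed carboalumination (Negishi methylalumination) adds CH3 and Al syn across the terminal alkyne with the methyl on the internal carbon, and iodinolysis of the C–Al bond with retention fixes the C13=C14 double bond as E.

Step 14
Reactants: 13 tert-butyl{[(2R,6R)-2,6-dimethyloct-7-yn-1-yl]oxy}diphenylsilane; 21 3-[(4E)-5-iodo-4-methylpent-4-en-1-yl]furan
Product: 24 tert-butyl{[(2R,6R,7E,9E)-13-(furan-3-yl)-2,6,10-trimethyltrideca-7,9-dien-1-yl]oxy}diphenylsilane, via alkenylzirconocene chloride 22 (not isolated), via alkenylzinc chloride 23 (not isolated)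
Conditions: Cp2Zr(H)Cl, THF, rt; ZnCl2, THF, 0 °C; then 21, Pd(PPh3)4 (5 mol%), rt
Reagents that add atoms: none
Why: Hydrozirconation is a syn addition that puts zirconium on the terminal carbon C12, and transmetalation to zinc followed by Negishi alkenyl–alkenyl coupling under zerovalent palladium proceeds with retention at both sp2 carbons, so the C11=C12 bond is formed E and the new C12–C13 bond completes the (11E,13E)-diene.

Step 15
Reactants: 24 tert-butyl{[(2R,6R,7E,9E)-13-(furan-3-yl)-2,6,10-trimethyltrideca-7,9-dien-1-yl]oxy}diphenylsilane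
Product: 25 (2R,6R,7E,9E)-13-(furan-3-yl)-2,6,10-trimethyltrideca-7,9-dien-1-ol
Conditions: TBAF, THF, 0 °C → rt
Reagents that add atoms: none
Why: Fluoride-induced cleavage of the Si–O bond frees the C5 hydroxyl while the diene and the furan, which are insensitive to fluoride, stay intact.

Step 16
Reactants: 25 (2R,6R,7E,9E)-13-(furan-3-yl)-2,6,10-trimethyltrideca-7,9-dien-1-ol
Product: 26 3-[(4E,6E,8R,12R)-13-iodo-4,8,12-trimethyltrideca-4,6-dien-1-yl]furan
Conditions: PPh3, imidazole, I2, CH2Cl2, 0 °C (I2 added before 25)
Reagents that add atoms: iodine, II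
Why: Appel-type iodination activates the primary alcohol as an oxyphosphonium ion that iodide displaces by SN2 at C5, and pre-forming the phosphine–iodine adduct keeps free iodine away from the diene and the furan.

Step 17
Reactants: 27 L-threonine
Product: 28 (2S,3R)-2-bromo-3-hydroxybutanoic acid
Conditions: NaNO2, KBr, H2SO4 (aq.), −5 → 0 °C
Reagents that add atoms: potassium bromide, [K+].[Br-]
Why: Diazotisation of the α-amino acid in the presence of bromide replaces NH2 by Br with overall retention at C2 through carboxylate-assisted double inversion, and C3 is not involved.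

Step 18
Reactants: 28 (2S,3R)-2-bromo-3-hydroxybutanoic acid
Product: 29 potassium (2R,3R)-3-methyloxirane-2-carboxylate
Conditions: KOH (2 equiv), EtOH, −20 °C → rt
Reagents that add atoms: potassium hydroxide, [K+].[OH-]
Why: Intramolecular Williamson etherification, in which the C3 alkoxide displaces bromide from C2 with inversion, gives the cis-epoxide and sets the future C3–O centre of the target in its final spatial arrangement.

Step 19
Reactants: 29 potassium (2R,3R)-3-methyloxirane-2-carboxylate
Product: 31 (2R,3R)-N-methoxy-N,3-dimethyloxirane-2-carboxamide, via mixed pivalic anhydride 30 (not isolated)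
Conditions: t-BuCOCl, THF/MeCN, 0 °C; then MeNHOMe·HCl, Et3N, 0 °C → rt
Reagents that add atoms: N,O-dimethylhydroxylamine hydrochloride, CNOC.Cl
Why: Mixed-anhydride amidation, in which the amine attacks the less hindered and more electrophilic oxirane carbonyl of the pivalic anhydride, gives the Weinreb amide without opening the epoxide.

Step 20
Reactants: 31 (2R,3R)-N-methoxy-N,3-dimethyloxirane-2-carboxamide
Product: 32 (2S,3S)-3-chloro-2-hydroxy-N-methoxy-N-methylbutanamide
Conditions: HCl (4 M in 1,4-dioxane), CH2Cl2, −20 → 0 °C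
Reagents that add atoms: hydrogen chloride, Cl
Why: Acid-promoted SN2 opening of the protonated oxirane, in which chloride attacks C3 (remote from the electron-withdrawing carbonyl that disfavours attack at C2) with inversion, sets the C–Cl centre as (3S) and leaves the carbinol centre untouched (its descriptor becomes S by priority only).

Step 21
Reactants: 32 (2S,3S)-3-chloro-2-hydroxy-N-methoxy-N-methylbutanamide
Product: 33 (2S,3S)-3-chloro-N-methoxy-N-methyl-2-[(triethylsilyl)oxy]butanamide
Conditions: TESCl, imidazole, CH2Cl2, 0 °C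
Reagents that add atoms: chlorotriethylsilane, CC[Si](Cl)(CC)CC
Why: Silylation of the secondary hydroxyl with a weak base that does not re-close the chlorohydrin gives a triethylsilyl ether, chosen because it can later be removed under nearly neutral conditions.

Step 22
Reactants: 26 3-[(4E,6E,8R,12R)-13-iodo-4,8,12-trimethyltrideca-4,6-dien-1-yl]furan; 33 (2S,3S)-3-chloro-N-methoxy-N-methyl-2-[(triethylsilyl)oxy]butanamide
Product: 36 (2S,3S,6R,10R,11E,13E)-2-chloro-17-(furan-3-yl)-6,10,14-trimethyl-3-[(triethylsilyl)oxy]heptadeca-11,13-dien-4-one, via alkyllithium 34 (not isolated), via lithium hemiaminal alkoxide 35 (not isolated)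
Conditions: t-BuLi (2.1 equiv), Et2O/pentane, −78 °C; then 33 (1.5 equiv), −78 → −40 °C; aq. NH4Cl
Reagents that add atoms: none
Why: Iodine–lithium exchange at −78 °C (the second equivalent of t-BuLi destroys the tert-butyl iodide) gives the primary alkyllithium, whose addition to the Weinreb amide stops at the chelated tetrahedral adduct and releases the C4 ketone only on work-up, forming the C4–C5 bond without touching any stereocentre.

Step 23
Reactants: 36 (2S,3S,6R,10R,11E,13E)-2-chloro-17-(furan-3-yl)-6,10,14-trimethyl-3-[(triethylsilyl)oxy]heptadeca-11,13-dien-4-one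
Product: 37 (2S,3S,6R,10R,11E,13E)-2-chloro-17-(furan-3-yl)-3-hydroxy-6,10,14-trimethylheptadeca-11,13-dien-4-one
Conditions: HF·pyridine, pyridine, THF, 0 °C
Reagents that add atoms: none
Why: Buffered fluoride cleavage of the labile triethylsilyl ether under mildly acidic conditions avoids the base-induced epoxide closure or elimination open to a β-chloro-α-hydroxy ketone and spares the furan and the diene.

Compound list
1 | (S)-3-bromo-2-methylpropan-1-ol | BrC[C@@H](C)CO | starting material
2 | (S)-(3-bromo-2-methylpropoxy)(tert-butyl)diphenylsilane | BrC[C@@H](C)CO[Si](c1ccccc1)(c1ccccc1)C(C)(C)C | intermediate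
3 | {(S)-3-[(tert-butyldiphenylsilyl)oxy]-2-methylpropyl}magnesium bromide | Br[Mg]C[C@@H](C)CO[Si](c1ccccc1)(c1ccccc1)C(C)(C)C | intermediate
4 | (R)-4-[(tert-butyldiphenylsilyl)oxy]-3-methylbutanoic acid | OC(=O)C[C@@H](C)CO[Si](c1ccccc1)(c1ccccc1)C(C)(C)C | intermediate
5 | (S)-[(3-bromo-2-methylpropoxy)methyl]benzene | BrC[C@@H](C)COCc1ccccc1 | intermediate
6 | diethyl malonate | CCOC(=O)CC(=O)OCC | starting material
7 | diethyl (R)-2-[3-(benzyloxy)-2-methylpropyl]malonate | CCOC(=O)C(C[C@@H](C)COCc1ccccc1)C(=O)OCC | intermediate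
8 | (R)-2-[3-(benzyloxy)-2-methylpropyl]malonic acid | OC(=O)C(C[C@@H](C)COCc1ccccc1)C(O)=O | intermediate
9 | (R)-5-(benzyloxy)-4-methylpentanoic acid | OC(=O)CC[C@@H](C)COCc1ccccc1 | intermediate
10 | {[(2R,6R)-7-(benzyloxy)-2,6-dimethylheptyl]oxy}(tert-butyl)diphenylsilane | CC(C)(C)[Si](c1ccccc1)(c1ccccc1)OC[C@H](C)CCC[C@@H](C)COCc1ccccc1 | intermediate
11 | (2R,6R)-7-[(tert-butyldiphenylsilyl)oxy]-2,6-dimethylheptan-1-ol | CC(C)(C)[Si](c1ccccc1)(c1ccccc1)OC[C@H](C)CCC[C@@H](C)CO | intermediate
12 | (2R,6R)-7-[(tert-butyldiphenylsilyl)oxy]-2,6-dimethylheptanal | CC(C)(C)[Si](c1ccccc1)(c1ccccc1)OC[C@H](C)CCC[C@@H](C)C=O | intermediate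
13 | tert-butyl{[(2R,6R)-2,6-dimethyloct-7-yn-1-yl]oxy}diphenylsilane | CC(C)(C)[Si](c1ccccc1)(c1ccccc1)OC[C@H](C)CCC[C@@H](C)C#C | intermediate
14 | (5-chloropent-1-yn-1-yl)trimethylsilane | C[Si](C)(C)C#CCCCCl | starting material
15 | (5-iodopent-1-yn-1-yl)trimethylsilane | C[Si](C)(C)C#CCCCI | intermediate
16 | 3-bromofuran | Brc1ccoc1 | starting material
17 | iodo[5-(trimethylsilyl)pent-4-yn-1-yl]zinc | C[Si](C)(C)C#CCCC[Zn]I | intermediate
18 | [5-(furan-3-yl)pent-1-yn-1-yl]trimethylsilane | C[Si](C)(C)C#CCCCc1ccoc1 | intermediate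
19 | 3-(pent-4-yn-1-yl)furan | C#CCCCc1ccoc1 | intermediate
20 | [(1E)-5-(furan-3-yl)-2-methylpent-1-en-1-yl]dimethylalumane | C[Al](C)/C=C(\C)CCCc1ccoc1 | intermediate
21 | 3-[(4E)-5-iodo-4-methylpent-4-en-1-yl]furan | I/C=C(\C)CCCc1ccoc1 | intermediate
22 | chlorobis(η5-cyclopentadienyl)[(1E,3R,7R)-8-[(tert-butyldiphenylsilyl)oxy]-3,7-dimethyloct-1-en-1-yl]zirconium | CC(C)(C)[Si](c1ccccc1)(c1ccccc1)OC[C@H](C)CCC[C@@H](C)/C=C/[Zr](Cl)(C1C=CC=C1)C1C=CC=C1 | intermediate
23 | chloro[(1E,3R,7R)-8-[(tert-butyldiphenylsilyl)oxy]-3,7-dimethyloct-1-en-1-yl]zinc | CC(C)(C)[Si](c1ccccc1)(c1ccccc1)OC[C@H](C)CCC[C@@H](C)/C=C/[Zn]Cl | intermediate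
24 | tert-butyl{[(2R,6R,7E,9E)-13-(furan-3-yl)-2,6,10-trimethyltrideca-7,9-dien-1-yl]oxy}diphenylsilane | CC(C)(C)[Si](c1ccccc1)(c1ccccc1)OC[C@H](C)CCC[C@@H](C)/C=C/C=C(\C)CCCc1ccoc1 | intermediate
25 | (2R,6R,7E,9E)-13-(furan-3-yl)-2,6,10-trimethyltrideca-7,9-dien-1-ol | OC[C@H](C)CCC[C@@H](C)/C=C/C=C(\C)CCCc1ccoc1 | intermediate
26 | 3-[(4E,6E,8R,12R)-13-iodo-4,8,12-trimethyltrideca-4,6-dien-1-yl]furan | IC[C@H](C)CCC[C@@H](C)/C=C/C=C(\C)CCCc1ccoc1 | intermediate
27 | L-threonine | C[C@@H](O)[C@H](N)C(O)=O | starting material
28 | (2S,3R)-2-bromo-3-hydroxybutanoic acid | C[C@@H](O)[C@H](Br)C(O)=O | intermediate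
29 | potassium (2R,3R)-3-methyloxirane-2-carboxylate | C[C@H]1O[C@H]1C(=O)[O-].[K+] | intermediate
30 | (2R,3R)-3-methyloxirane-2-carboxylic pivalic anhydride | C[C@H]1O[C@H]1C(=O)OC(=O)C(C)(C)C | intermediate
31 | (2R,3R)-N-methoxy-N,3-dimethyloxirane-2-carboxamide | C[C@H]1O[C@H]1C(=O)N(C)OC | intermediate
32 | (2S,3S)-3-chloro-2-hydroxy-N-methoxy-N-methylbutanamide | C[C@H](Cl)[C@@H](O)C(=O)N(C)OC | intermediate
33 | (2S,3S)-3-chloro-N-methoxy-N-methyl-2-[(triethylsilyl)oxy]butanamide | C[C@H](Cl)[C@@H](O[Si](CC)(CC)CC)C(=O)N(C)OC | intermediate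
34 | [(2S,6R,7E,9E)-13-(furan-3-yl)-2,6,10-trimethyltrideca-7,9-dien-1-yl]lithium | [Li]C[C@H](C)CCC[C@@H](C)/C=C/C=C(\C)CCCc1ccoc1 | intermediate
35 | lithium (2S,3S,6R,10R,11E,13E)-2-chloro-17-(furan-3-yl)-4-[methoxy(methyl)amino]-6,10,14-trimethyl-3-[(triethylsilyl)oxy]heptadeca-11,13-dien-4-olate (C4 epimers) | [Li]OC(C[C@H](C)CCC[C@@H](C)/C=C/C=C(\C)CCCc1ccoc1)(N(C)OC)[C@H](O[Si](CC)(CC)CC)[C@H](C)Cl | intermediate
36 | (2S,3S,6R,10R,11E,13E)-2-chloro-17-(furan-3-yl)-6,10,14-trimethyl-3-[(triethylsilyl)oxy]heptadeca-11,13-dien-4-one | C/C(=C\C=C\[C@H](C)CCC[C@@H](C)CC(=O)[C@H](O[Si](CC)(CC)CC)[C@H](C)Cl)CCCc1ccoc1 | intermediate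
37 | (2S,3S,6R,10R,11E,13E)-2-chloro-17-(furan-3-yl)-3-hydroxy-6,10,14-trimethylheptadeca-11,13-dien-4-one | C/C(=C\C=C\[C@H](C)CCC[C@@H](C)CC(=O)[C@H](O)[C@H](C)Cl)CCCc1ccoc1 | target

Total step count: 23.
Longest linear sequence: 12 steps (steps 3, 4, 5, 6, 7, 8, 9, 14, 15, 16, 22 and 23, from 1 to 37).

Steps most likely to fail

Step 6. Statistical homocoupling, together with anodic over-oxidation of the primary radicals (ether and alkene by-products) or of the aryl-bearing protecting groups, may consume both acids before enough hetero-coupled product forms. The fallback makes the same C7–C8 bond by a polar, copper-catalysed alkyl–alkyl coupling and sets out from 9 and from 2. Acid 9 would be reduced with BH3·THF to (R)-5-(benzyloxy)-4-methylpentan-1-ol F1, which PPh3/I2/imidazole would convert into (R)-{[(5-iodo-2-methylpentyl)oxy]methyl}benzene F2. The Grignard reagent 3, generated from 2 as in step 2, would then be coupled with F2 under Li2CuCl4 catalysis (THF, −20 → 0 °C) to give 10, where the route is rejoined.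

Step 22. Deprotonation at C3 of the amide followed by β-elimination of chloride, metalation of the furan by the organolithium, or protonation of the alkyllithium before it adds would erode the fragment union. The fallback is a base-free ketone synthesis by Fukuyama coupling and sets out from 29 and 26. Salt 29 would be activated as anhydride 30 and treated with EtSH/Et3N to give S-ethyl (2R,3R)-3-methyloxirane-2-carbothioate F3; HCl in dioxane would open it to S-ethyl (2S,3S)-3-chloro-2-hydroxybutanethioate F4, and TESCl/imidazole would give S-ethyl (2S,3S)-3-chloro-2-[(triethylsilyl)oxy]butanethioate F5. Iodide 26 would be converted with Zn dust/LiCl in THF into iodo[(2R,6R,7E,9E)-13-(furan-3-yl)-2,6,10-trimethyltrideca-7,9-dien-1-yl]zinc F6, which should couple with F5 under PdCl2(PPh3)2 catalysis in toluene/THF at rt to give 36, rejoining the route before step 23.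

Step 20. Loss of regiocontrol in the oxirane opening (chloride entering at C2 next to the amide carbonyl), or reclosure of the chlorohydrin during work-up, would give a wrong or mixed head group. The fallback moves the ring opening to the free carboxylic acid, the substrate class for which β-attack of hydrogen halides on glycidic acids is classical, and sets out from 29. Treatment with HCl (2 M in Et2O, 2.2 equiv, 0 °C) would liberate the epoxy acid and open it at C3 to (2S,3S)-3-chloro-2-hydroxybutanoic acid F7. This would be amidated directly with MeNHOMe·HCl, EDC·HCl, HOBt and N-methylmorpholine in CH2Cl2 to give 32, where the route is rejoined.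

Further compounds
F1 | step 6 | (R)-5-(benzyloxy)-4-methylpentan-1-ol | OCCC[C@@H](C)COCc1ccccc1
F2 | step 6 | (R)-{[(5-iodo-2-methylpentyl)oxy]methyl}benzene | ICCC[C@@H](C)COCc1ccccc1
F3 | step 22 | S-ethyl (2R,3R)-3-methyloxirane-2-carbothioate | C[C@H]1O[C@H]1C(=O)SCC
F4 | step 22 | S-ethyl (2S,3S)-3-chloro-2-hydroxybutanethioate | C[C@H](Cl)[C@@H](O)C(=O)SCC
F5 | step 22 | S-ethyl (2S,3S)-3-chloro-2-[(triethylsilyl)oxy]butanethioate | C[C@H](Cl)[C@@H](O[Si](CC)(CC)CC)C(=O)SCC
F6 | step 22 | iodo[(2R,6R,7E,9E)-13-(furan-3-yl)-2,6,10-trimethyltrideca-7,9-dien-1-yl]zinc | I[Zn]C[C@H](C)CCC[C@@H](C)/C=C/C=C(\C)CCCc1ccoc1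
F7 | step 20 | (2S,3S)-3-chloro-2-hydroxybutanoic acid | C[C@H](Cl)[C@@H](O)C(O)=O
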